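## Analysis of the target

The target is an isoflavone. Rings A and C form a 5,7-dihydroxychromen-4-one, and C3 of this chromone carries ring B (C1' to C6'). Ring B has a free hydroxyl on C2' and a 2H-pyran fused across C3' and C4' (pyran atoms O1'', C2'', C3'', C4''; C4'' sits on C3' and O1'' on C4'). The only stereocentre is C2'', a fully substituted ether carbon bearing O1'', a methyl group, a hydroxymethyl group and the C3''=C4'' alkene, with S configuration. No neighbouring centre can relay chirality to it, so it has to be brought in intact or set on its own. The sensitive points are these: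

- The tertiary, allylic C2''–O bond ionises in strong acid, and the 2H-chromene opens to an ortho-quinone methide under UV light or strong heat, which would scramble C2''.
- The electron-rich styrene-type alkene rules out hydrogenolysis and electrophilic oxidants such as trivalent thallium or hypervalent iodine.
- C2 of the chromone is a Michael acceptor for hydroxide and alkoxide.

The difficulty lies in telling methyl from hydroxymethyl at a quaternary ether carbon, in placing four contiguous substituents on ring B, and in building ring C without reagents that attack the chromene. The strategy rests on the C3''=C4'' double bond: it is the only C=C of the pyran and links C3' of ring B to the stereocentre. If this bond is made last from two vinyl groups, C2'' can enter as a finished tertiary allylic alcohol whose oxygen is bonded to C4' without any bond at the stereocentre being broken.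

## Retrosynthetic reasoning

**28 back to 22.** The last operations only unmask oxygen. Both acetals of 26 fall in one acid step. Before that, the C5–O and C7–O bonds of ring A are traced back through diallyl ether 24 to the two C–F bonds of 22. Cutting at the aryl carbon, not at an oxygen–protecting-group bond of a ready-made trioxygenated ring, lets ring A come from the simple acyl chloride 19 and gives ring C an ortho leaving group for its own closure. The forward steps must exchange two fluorines for alkoxide without destroying the chromone and must remove allyl without acid strength or hydrogen.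

**22 back to 18 and 19.** Ring C is cut at O1–C8a and at C3–C4. The first cut leads to enol 21, whose oxygen displaces an ortho fluorine. The second leads through enaminone 20 to enamine 18 and acyl chloride 19. The C3–C1' bond is not cut at all. A cross-coupling there would need a metalated or halogenated ring B, whereas the formyl carbon of 12 can become C3 directly. No oxidant is needed, so the chromene alkene is never exposed to one.

**18 back to 12 and 15.** The enamine double bond (future C2=C3) is cut by olefination. Phosphine oxide 15, made from 13, delivers the future C2 with nitrogen already attached. This gives the enamine in one step from aldehyde 12 and avoids both a free arylacetaldehyde and an acidic enol ether hydrolysis.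

**12 back to 11.** The C3''=C4'' bond is cut to two vinyl groups, one on C3' and one on C2''. This is the only ring bond whose formation leaves all four bonds of the stereocentre alone. The forward reaction has to close a six-membered ring between a hindered styrene and a vinyl group on a quaternary carbon, in the presence of an aldehyde and two acetals.

**11 back to 5 and 9.** The ether is cut on the aryl side (C4'–O), not at O–C2''. Making the O–C2'' bond would mean substitution at a tertiary carbon and loss of configuration. Making the aryl–O bond from potassium alkoxide 10 and fluoroarene 5, activated by the para formyl group, keeps the configuration by construction. The primary oxygen is protected as an acetal and not as a silyl ether, because a silyl group next to a potassium tert-alkoxide shifts to the neighbouring oxygen and the freed primary alkoxide would then be arylated instead.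

**9 back to 6.** The vinyl group of 9 is cut between its two carbons. Epoxide 7 supplies the inner carbon and a sulfur ylide the outer one, by way of betaine 8. The stereocentre is bought with (R)-2-methylglycidol 6, and its C–O bond is never broken.

**5 back to 1.** The vinyl group is cut from the ring at C3 (cross-coupling of bromide 4) and the formyl group at C1 (ortho-formylation of phenol 1 through 2 to 3). Phenol 1 already has bromine between hydroxyl and fluorine, so the 1,2,3,4-pattern of ring B needs no regiochemical decision. The vinyl group must go in before the ether, because an aryl–palladium species next to a pendant allyl ether would cyclise by a Heck path.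

## Alternatives that were turned down

**Alternative 1: ring B grown on the chromone by Danheiser benzannulation.**
- Disconnection: four bonds of ring B (C1'–C2', C2'–C3', C4'–C5', C5'–C6') are cut, leaving diazo ketone A2, which carries the chromone on an enone arm, and siloxy enyne A3.
- Forward key step: loss of nitrogen from A2 and Wolff shift give a vinylketene. A3 adds to it in a [2+2] step, the cyclobutenone opens, and the dienylketene closes to phenol A1, with the free hydroxyl on C2', the propenyl group on C3' and the silyl ether on C4'.
- For: the whole substitution pattern of ring B and its attachment to C3 come from one pericyclic cascade with regiochemistry fixed by mechanism, and the two ring B oxygens are differentiated from the start. On this point it is stronger than the chosen route, which buys the pattern with 1 and then needs several steps for ring C.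
- Against: it says nothing about C2''. From A1 the tertiary ether would have to be made on a phenol with no para acceptor. That means ionising allyl chemistry, which racemises unless a chiral catalyst controls it, followed by a ring-closing metathesis with the propenyl group. The key step of the chosen route would therefore still be needed. A2 combines a diazo ketone with a photoreactive, electrophilic chromone, A3 is a sensitive ynol ether whose alkene can also react, and both need several steps.
- Comparison: more steps and more untested ground. The chosen route instead offers a stereocentre from the chiral pool that no step can touch.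

**Alternative 2: oxa-[3+3] annulation, arene made later.**
- Disconnection: C3'–C4'' and O–C2'' are cut together while ring B is still cyclohexane-1,3-dione A5; the partner is enal A6 and the product is dihydrochromenone A4.
- Forward key step: Knoevenagel condensation of A5 at C2 with A6, then 6π electrocyclisation of the 1-oxatriene.
- For: one metal-free step from cheap achiral materials forms both pyran bonds. In step count to the pyran ring it clearly beats the chosen route, which needs seven steps to reach 12.
- Against: A4 is achiral, with two identical silyloxymethyl arms on C2''. The target needs these enantiotopic arms told apart at a quaternary carbon with no nearby handle, and one of them reduced to methyl at a neopentyl position. The electrocyclisation is reversible, so C2'' would not be configurationally safe before aromatisation. The ring must then be dehydrogenated to the phenol in the presence of the chromene alkene, and C1' still needs its carbon substituent.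
- Comparison: shorter to the ring, far longer to the single enantiomer. The chosen route offers the absolute configuration from its first compound and a benzene ring that needs no oxidation.

**Alternative 3: ring C by rhodium-catalysed aldehyde C–H annulation.**
- Disconnection: C3–C4 and O1–C2 of ring C are cut, giving salicylaldehyde A8 and aryl silyl alkyne A9; the product is 2-silylisoflavone A7.
- Forward key step: the phenoxide of A8 directs rhodium into the formyl C–H bond, the acyl–rhodium species adds across the alkyne of A9 with silicon ending on C2, and C–O reductive elimination closes ring C while an oxidant returns the metal.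
- For: the two halves are joined in one step and ring A arrives with both oxygens in place as acetals, so no fluorine has to be exchanged. On this point it is stronger than steps 9 to 13 of the chosen route.
- Against: A9 already contains the chiral chromene. The strategy therefore leaves the stereocentre and the pyran unsolved and would lean on a closure like step 7 anyway, followed by conversion of an aldehyde such as 12 into the alkyne. The alkyne carries an aryl group with two ortho substituents, so rate and regiochemistry of insertion are uncertain. The acyl–metal species can lose CO, the formyl group of A8 is flanked by two oxygens, the electron-rich chromene alkene meets a hot oxidising copper salt, and a desilylation step is added.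
- Comparison: a more convergent end, but riskier and no shorter overall. The chosen route uses only substitution chemistry at ring C and places its one demanding step where the stereocentre is a spectator.

Key step: step 7

Remarks on the chemistry:
- Q stands for the (2S)-5-(methoxymethoxy)-2-[(methoxymethoxy)methyl]-2-methyl-2H-chromen-6-yl group.
- In steps 12 to 14 two like groups react in turn. The order written (C7 before C5 in step 12, O7 before O5 in step 13, aryl acetal before alkyl acetal in step 14) is the expected one and has no bearing on the product.
- Enaminone 20 is drawn E; either geometry serves.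

## Route

Step 1
Reactants: 1 2-bromo-3-fluorophenol
Product: 3 3-bromo-4-fluoro-2-hydroxybenzaldehyde, via 2-bromo-3-fluoro-6-(hydroxymethyl)phenol 2 (not isolated)
Conditions: MgCl2, Et3N, (CH2O)n, MeCN, reflux
Reagents that add atoms: formaldehyde (as paraformaldehyde), C=O
Why: Magnesium-mediated ortho-formylation of a phenol (Casnati–Skattebøl): the magnesium phenoxide delivers formaldehyde to the only free ortho position and a second equivalent oxidises benzylic alcohol 2 by hydride transfer. Bromine already sits between hydroxyl and fluorine, so the pattern of ring B is fixed without a regiochemical choice.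

Step 2
Reactants: 3 3-bromo-4-fluoro-2-hydroxybenzaldehyde
Product: 4 3-bromo-4-fluoro-2-(methoxymethoxy)benzaldehyde
Conditions: MOMCl, iPr2NEt, CH2Cl2, 0 °C to rt
Reagents that add atoms: chloromethyl methyl ether, COCCl
Why: O-alkylation of the phenol with an α-chloro ether, the hindered amine taking up HCl. The acetal masks the C2' oxygen against base, organolithium and the ruthenium carbene of later steps.

Step 3
Reactants: 4 3-bromo-4-fluoro-2-(methoxymethoxy)benzaldehyde
Product: 5 4-fluoro-2-(methoxymethoxy)-3-vinylbenzaldehyde
Conditions: CH2=CHBpin, PdCl2(dppf) (3 mol%), K2CO3, 1,4-dioxane/H2O, 85 °C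
Reagents that add atoms: 4,4,5,5-tetramethyl-2-vinyl-1,3,2-dioxaborolane, C=CB1OC(C)(C)C(C)(C)O1
Why: Suzuki–Miyaura coupling; oxidative addition into the C–Br bond is helped by the para formyl group, and the aldehyde and the aryl fluoride are inert to zerovalent palladium and aqueous carbonate at this temperature. The vinyl group goes in before the tertiary ether so that no aryl–palladium species sits next to a pendant allyl ether.

Step 4
Reactants: 6 (R)-2-methylglycidol
Product: 7 (S)-2-[(methoxymethoxy)methyl]-2-methyloxirane
Conditions: MOMCl, iPr2NEt, CH2Cl2, 0 °C to rt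
Reagents that add atoms: chloromethyl methyl ether, COCCl
Why: Acetal protection of the primary alcohol under non-acidic conditions that leave the 2,2-disubstituted epoxide closed. The stereocentre is not touched; the descriptor changes from R to S only because the acetal raises the rank of the CH2O arm above the ring CH2. An acetal is used because it cannot migrate to the tertiary alkoxide in step 6.

Step 5
Reactants: 7 (S)-2-[(methoxymethoxy)methyl]-2-methyloxirane
Product: 9 (S)-1-(methoxymethoxy)-2-methylbut-3-en-2-ol, via sulfonium betaine 8 (not isolated)
Conditions: Me3SI, n-BuLi (3 equiv each), THF, −10 °C to rt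
Reagents that add atoms: trimethylsulfonium iodide, C[S+](C)C.[I-]
Why: One-carbon homologation of an epoxide to an allylic alcohol with excess dimethylsulfonium methylide: the ylide opens the epoxide at its unsubstituted CH2, and further ylide removes a proton from betaine 8 so that dimethyl sulfide leaves and the vinyl group forms. The C–O bond at the stereocentre is never broken, so the configuration of 6 is kept.

Step 6
Reactants: 9 (S)-1-(methoxymethoxy)-2-methylbut-3-en-2-ol; 5 4-fluoro-2-(methoxymethoxy)-3-vinylbenzaldehyde
Product: 11 2-(methoxymethoxy)-4-{[(2S)-1-(methoxymethoxy)-2-methylbut-3-en-2-yl]oxy}-3-vinylbenzaldehyde, via potassium alkoxide 10 (not isolated)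
Conditions: KN(SiMe3)2 (0.95 equiv on 9), THF, 0 °C; then 5, 0 °C to rt
Reagents that add atoms: none
Why: Nucleophilic aromatic substitution: tert-alkoxide 10 adds at C4 of 5, para to the formyl group, and fluoride leaves, the known route to hindered alkyl aryl ethers from tertiary alcohols and fluoroarenes. The amide base is kept below the amount of alcohol so that none is left to attack the aldehyde. The new bond is the aryl C–O bond, so the stereocentre keeps all four of its bonds.

Step 7
Reactants: 11 2-(methoxymethoxy)-4-{[(2S)-1-(methoxymethoxy)-2-methylbut-3-en-2-yl]oxy}-3-vinylbenzaldehyde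
Product: 12 (S)-5-(methoxymethoxy)-2-[(methoxymethoxy)methyl]-2-methyl-2H-chromene-6-carbaldehyde
Conditions: RuCl2(PCy3)(H2IMes)(=CHPh) (second-generation Grubbs catalyst, 5 mol%), CH2Cl2 (0.01 M), 40 °C, dark
Reagents that add atoms: none
Why: Ring-closing olefin metathesis, known for 2-vinylaryl 1,1-disubstituted allyl ethers, which give 2,2-disubstituted 2H-chromenes. The ruthenium benzylidene should exchange first with the styrene-type vinyl group on C3', the less hindered alkene, to give an aryl carbene that the flanking oxygens may hold as a chelate like that of isopropoxybenzylidene catalysts, which are themselves active. This carbene adds across the vinyl group on C2'' in a [2+2] step, and cycloreversion of the ruthenacyclobutane forms the C3''–C4'' double bond and releases the metal as a methylidene, with loss of ethene. The pyran closes as a six-membered ring with both reacting alkene carbons inside it, so only the cis alkene can form. No stereocentre is created; C2'' is a spectator with all four bonds untouched, so the S configuration of 11 passes into 12. The selectivity needed is ring closure over intermolecular cross-metathesis, and the ortho placing of the two alkenes, the two extra substituents on C2'' and high dilution secure it. The aldehyde and both acetals are inert to the neutral catalyst, and 40 °C is well below the temperature at which the aryl allyl ether would rearrange by a Claisen path to C5'.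

Step 8
Reactants: 13 diphenylphosphine oxide
Product: 15 4-[(diphenylphosphoryl)methyl]morpholine, via morpholin-4-ylmethanol 14 (not isolated)
Conditions: morpholine, (CH2O)n, toluene, reflux, Dean–Stark
Reagents that add atoms: morpholine, C1COCCN1; formaldehyde (as paraformaldehyde), C=O
Why: Phospha-Mannich condensation (Kabachnik–Fields type): the P–H compound adds to the iminium ion formed from hemiaminal 14, and water is removed azeotropically.

Step 9
Reactants: 15 4-[(diphenylphosphoryl)methyl]morpholine; 12 (S)-5-(methoxymethoxy)-2-[(methoxymethoxy)methyl]-2-methyl-2H-chromene-6-carbaldehyde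
Product: 18 4-[(E)-2-Q-ethenyl]morpholine, via lithiated phosphine oxide 16 (not isolated), via lithium alkoxide adduct 17 (not isolated)
Conditions: 15, n-BuLi, THF, −78 °C; 12, −78 to 0 °C; KOtBu, 0 °C to rt
Reagents that add atoms: none
Why: Horner–Wittig enamine synthesis: α-lithio phosphine oxide 16 adds to the non-enolisable aldehyde, and after cation exchange the potassium alkoxide of 17 loses diphenylphosphinate by syn-elimination to give the conjugated E enamine. This supplies the future C2 of the chromone with nitrogen attached and avoids both a free arylacetaldehyde and acid.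

Step 10
Reactants: 18 4-[(E)-2-Q-ethenyl]morpholine; 19 2,4,6-trifluorobenzoyl chloride
Product: 20 (E)-3-(morpholin-4-yl)-2-Q-1-(2,4,6-trifluorophenyl)prop-2-en-1-one
Conditions: Et3N, CH2Cl2, 0 °C to rt
Reagents that add atoms: none
Why: Stork-type C-acylation of an enamine: the β-carbon attacks the aroyl chloride and triethylamine takes up HCl to leave the vinylogous amide. The acid chloride has no α-hydrogen, so no ketene path competes.

Step 11
Reactants: 20 (E)-3-(morpholin-4-yl)-2-Q-1-(2,4,6-trifluorophenyl)prop-2-en-1-one
Product: 22 5,7-difluoro-3-Q-4H-chromen-4-one, via hydroxymethylene ketone 21 (not isolated)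
Conditions: 0.5 M aq. HCl, THF, 0 °C; extraction; then K2CO3, DMF, rt to 50 °C
Reagents that add atoms: water, O
Why: Brief mild acid hydrolyses the vinylogous amide to chelated enol 21. Carbonate then forms the enolate, whose oxygen displaces one of the two equivalent ortho fluorines (intramolecular SNAr, six-membered ring), as known for 2-fluoroaroyl 1,3-dicarbonyl enols. Acid is used for the hydrolysis so that the morpholine set free is protonated and cannot attack the fluoroarene.

Step 12
Reactants: 22 5,7-difluoro-3-Q-4H-chromen-4-one
Product: 24 5,7-bis(allyloxy)-3-Q-4H-chromen-4-one, via monoallyl ether 23 (not isolated)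
Conditions: allyl alcohol, NaH, THF/DMF, 0 to 50 °C
Reagents that add atoms: allyl alcohol, C=CCO
Why: Two nucleophilic aromatic substitutions on the fluorochromone, at C7 (para to the C4 carbonyl) and then C5 (ortho to it), a known reaction of fluorinated chromones with alkoxides. Addition of alkoxide at C2 is reversible and, without water, cannot lead to cleavage of the ring. Allyl is chosen because it is removed later without acid strength or hydrogen.

Step 13
Reactants: 24 5,7-bis(allyloxy)-3-Q-4H-chromen-4-one
Product: 26 5,7-dihydroxy-3-Q-4H-chromen-4-one, via monoallyl ether 25 (not isolated)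
Conditions: Pd(PPh3)4 (5 mol%), morpholine, THF, rt, dark
Reagents that add atoms: none
Why: Tsuji–Trost deallylation: zerovalent palladium ionises each aryl allyl ether to a π-allyl complex and a phenoxide, and morpholine traps the allyl group. The ring C2''–O bond is also allylic but is fully substituted and lies nearly in the plane of the C3''–C4'' alkene, so it should not ionise and the stereocentre is kept.

Step 14
Reactants: 26 5,7-dihydroxy-3-Q-4H-chromen-4-one
Product: 28 5,7-dihydroxy-3-[(2S)-5-hydroxy-2-(hydroxymethyl)-2-methyl-2H-chromen-6-yl]-4H-chromen-4-one, via primary methoxymethyl ether 27 (not isolated)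
Conditions: 3 M HCl in MeOH/H2O, 50 °C, dark
Reagents that add atoms: none
Why: Acid-catalysed transacetalisation in methanol removes the aryl acetal and then the alkyl acetal, the solvent trapping each oxocarbenium ion as dimethoxymethane far faster than the ring alkene could. 2,2-Disubstituted 2H-chromenes are known to survive such conditions, and the C2''–O bond is not ionised.

## Compound list

1 | 2-bromo-3-fluorophenol | Oc1cccc(F)c1Br | starting material
2 | 2-bromo-3-fluoro-6-(hydroxymethyl)phenol | OCc1ccc(F)c(Br)c1O | intermediate
3 | 3-bromo-4-fluoro-2-hydroxybenzaldehyde | O=Cc1ccc(F)c(Br)c1O | intermediate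
4 | 3-bromo-4-fluoro-2-(methoxymethoxy)benzaldehyde | COCOc1c(C=O)ccc(F)c1Br | intermediate
5 | 4-fluoro-2-(methoxymethoxy)-3-vinylbenzaldehyde | COCOc1c(C=O)ccc(F)c1C=C | intermediate
6 | (R)-2-methylglycidol [(R)-(2-methyloxiran-2-yl)methanol] | C[C@@]1(CO)CO1 | starting material
7 | (S)-2-[(methoxymethoxy)methyl]-2-methyloxirane | C[C@@]1(COCOC)CO1 | intermediate
8 | (S)-[4-(methoxymethoxy)-3-methyl-3-oxidobutyl]dimethylsulfonium (betaine) | C[C@@]([O-])(COCOC)CC[S+](C)C | intermediate
9 | (S)-1-(methoxymethoxy)-2-methylbut-3-en-2-ol | C[C@@](O)(COCOC)C=C | intermediate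
10 | potassium (S)-1-(methoxymethoxy)-2-methylbut-3-en-2-olate | C[C@@]([O-])(COCOC)C=C.[K+] | intermediate
11 | 2-(methoxymethoxy)-4-{[(2S)-1-(methoxymethoxy)-2-methylbut-3-en-2-yl]oxy}-3-vinylbenzaldehyde | C[C@@](Oc1ccc(C=O)c(OCOC)c1C=C)(COCOC)C=C | intermediate
12 | (S)-5-(methoxymethoxy)-2-[(methoxymethoxy)methyl]-2-methyl-2H-chromene-6-carbaldehyde | C[C@@]1(COCOC)C=Cc2c(ccc(C=O)c2OCOC)O1 | intermediate
13 | diphenylphosphine oxide | O=[PH](c1ccccc1)c1ccccc1 | starting material
14 | morpholin-4-ylmethanol | OCN1CCOCC1 | intermediate
15 | 4-[(diphenylphosphoryl)methyl]morpholine | O=P(CN1CCOCC1)(c1ccccc1)c1ccccc1 | intermediate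
16 | [(diphenylphosphoryl)(morpholin-4-yl)methyl]lithium | [Li]C(N1CCOCC1)P(=O)(c1ccccc1)c1ccccc1 | intermediate
17 | lithium 2-(diphenylphosphoryl)-1-[(2S)-5-(methoxymethoxy)-2-[(methoxymethoxy)methyl]-2-methyl-2H-chromen-6-yl]-2-(morpholin-4-yl)ethan-1-olate (both new centres as mixtures) | C[C@@]1(COCOC)C=Cc2c(ccc(C([O-])C(N3CCOCC3)P(=O)(c3ccccc3)c3ccccc3)c2OCOC)O1.[Li+] | intermediate
18 | 4-{(E)-2-[(2S)-5-(methoxymethoxy)-2-[(methoxymethoxy)methyl]-2-methyl-2H-chromen-6-yl]ethenyl}morpholine | C[C@@]1(COCOC)C=Cc2c(ccc(/C=C/N3CCOCC3)c2OCOC)O1 | intermediate
19 | 2,4,6-trifluorobenzoyl chloride | O=C(Cl)c1c(F)cc(F)cc1F | starting material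
20 | (E)-2-[(2S)-5-(methoxymethoxy)-2-[(methoxymethoxy)methyl]-2-methyl-2H-chromen-6-yl]-3-(morpholin-4-yl)-1-(2,4,6-trifluorophenyl)prop-2-en-1-one | C[C@@]1(COCOC)C=Cc2c(ccc(/C(C(=O)c3c(F)cc(F)cc3F)=C\N3CCOCC3)c2OCOC)O1 | intermediate
21 | (Z)-3-hydroxy-2-[(2S)-5-(methoxymethoxy)-2-[(methoxymethoxy)methyl]-2-methyl-2H-chromen-6-yl]-1-(2,4,6-trifluorophenyl)prop-2-en-1-one | C[C@@]1(COCOC)C=Cc2c(ccc(/C(C(=O)c3c(F)cc(F)cc3F)=C/O)c2OCOC)O1 | intermediate
22 | 5,7-difluoro-3-[(2S)-5-(methoxymethoxy)-2-[(methoxymethoxy)methyl]-2-methyl-2H-chromen-6-yl]-4H-chromen-4-one | C[C@@]1(COCOC)C=Cc2c(ccc(-c3coc4cc(F)cc(F)c4c3=O)c2OCOC)O1 | intermediate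
23 | 7-(allyloxy)-5-fluoro-3-[(2S)-5-(methoxymethoxy)-2-[(methoxymethoxy)methyl]-2-methyl-2H-chromen-6-yl]-4H-chromen-4-one | C[C@@]1(COCOC)C=Cc2c(ccc(-c3coc4cc(OCC=C)cc(F)c4c3=O)c2OCOC)O1 | intermediate
24 | 5,7-bis(allyloxy)-3-[(2S)-5-(methoxymethoxy)-2-[(methoxymethoxy)methyl]-2-methyl-2H-chromen-6-yl]-4H-chromen-4-one | C[C@@]1(COCOC)C=Cc2c(ccc(-c3coc4cc(OCC=C)cc(OCC=C)c4c3=O)c2OCOC)O1 | intermediate
25 | 5-(allyloxy)-7-hydroxy-3-[(2S)-5-(methoxymethoxy)-2-[(methoxymethoxy)methyl]-2-methyl-2H-chromen-6-yl]-4H-chromen-4-one | C[C@@]1(COCOC)C=Cc2c(ccc(-c3coc4cc(O)cc(OCC=C)c4c3=O)c2OCOC)O1 | intermediate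
26 | 5,7-dihydroxy-3-[(2S)-5-(methoxymethoxy)-2-[(methoxymethoxy)methyl]-2-methyl-2H-chromen-6-yl]-4H-chromen-4-one | C[C@@]1(COCOC)C=Cc2c(ccc(-c3coc4cc(O)cc(O)c4c3=O)c2OCOC)O1 | intermediate
27 | 5,7-dihydroxy-3-[(2S)-5-hydroxy-2-[(methoxymethoxy)methyl]-2-methyl-2H-chromen-6-yl]-4H-chromen-4-one | C[C@@]1(COCOC)C=Cc2c(ccc(-c3coc4cc(O)cc(O)c4c3=O)c2O)O1 | intermediate
28 | 5,7-dihydroxy-3-[(2S)-5-hydroxy-2-(hydroxymethyl)-2-methyl-2H-chromen-6-yl]-4H-chromen-4-one | C[C@@]1(CO)C=Cc2c(ccc(-c3coc4cc(O)cc(O)c4c3=O)c2O)O1 | target

## Step count and risks

Total: 14 steps. Longest linear sequence: 11 steps, from 1 through steps 1, 2, 3, 6, 7, 9, 10, 11, 12, 13 and 14 to 28. Steps 4 and 5 and step 8 are side branches.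

**Step 7 (key step).** The carbene formed on C3' may rest as an oxygen chelate and turn over slowly, and the vinyl group on the fully substituted C2'' is slow to engage. Intermolecular cross-metathesis or simple stalling could then take over, and heating to force the closure invites Claisen rearrangement of the aryl allyl ether. The fallback closes the pyran through oxygen instead of through the alkene; it sets out from 9 and 4, returns at 12, and also bypasses step 6:
- Ozonolysis of 9 (O3, CH2Cl2/MeOH, −78 °C; Me2S) should give (R)-2-hydroxy-3-(methoxymethoxy)-2-methylpropanal F1, which cannot epimerise because its α-carbon bears no hydrogen.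
- Ohira–Bestmann homologation (dimethyl (1-diazo-2-oxopropyl)phosphonate, K2CO3, MeOH) should give (S)-1-(methoxymethoxy)-2-methylbut-3-yn-2-ol F2.
- Sonogashira coupling of F2 with bromide 4 (PdCl2(PPh3)2, CuI, Et3N) would form the C3'–C4'' bond in 4-fluoro-3-[(3S)-3-hydroxy-4-(methoxymethoxy)-3-methylbut-1-yn-1-yl]-2-(methoxymethoxy)benzaldehyde F3.
- Cis-semihydrogenation (H2, Pd on CaCO3 poisoned with Pb(OAc)2, quinoline) would give 4-fluoro-3-[(1Z,3S)-3-hydroxy-4-(methoxymethoxy)-3-methylbut-1-en-1-yl]-2-(methoxymethoxy)benzaldehyde F4.
- The potassium alkoxide of F4 (KN(SiMe3)2, THF) would displace the neighbouring fluorine intramolecularly and give 12.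

**Step 6.** Addition of the tert-alkoxide at a carbon flanked by the twisted vinyl group may be slow, so that attack of alkoxide on the formyl group and hydride-transfer disproportionation of the aldehyde compete. The fallback makes the ether by palladium-catalysed allylic substitution with the phenol as nucleophile; it sets out from 5 and returns at 11:
- 2-(Methylsulfonyl)ethanol and NaH in DMF should give 2-(methoxymethoxy)-4-[2-(methylsulfonyl)ethoxy]-3-vinylbenzaldehyde F5, which loses methyl vinyl sulfone in the same flask to give 4-hydroxy-2-(methoxymethoxy)-3-vinylbenzaldehyde F6.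
- Addition of F6 to racemic 2-methyl-2-vinyloxirane with zerovalent palladium (Pd2(dba)3·CHCl3) and a chiral bis(2-diphenylphosphinobenzamide) ligand of the Trost type is a known dynamic kinetic asymmetric route to tertiary aryl ethers. It would give 4-{[(2S)-1-hydroxy-2-methylbut-3-en-2-yl]oxy}-2-(methoxymethoxy)-3-vinylbenzaldehyde F7. The configuration would then come from the ligand, whose enantiomer would be chosen by correlation with 11 from step 6.
- MOMCl and iPr2NEt convert F7 into 11.

**Step 12.** Alkoxide may add at C2 and open the chromone, and the second displacement at C5 may stall once C7 carries a donor. The fallback brings ring A in with its oxygens already in place; it sets out from 18 and returns at 26. It also spares step 11, where loss of the formyl carbon by retro-Claisen cleavage during hydrolysis is the main worry: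
- Methyl 2,4,6-trihydroxybenzoate with allyl bromide and K2CO3 should give methyl 2,4,6-tris(allyloxy)benzoate F8.
- KOH in aqueous DMSO should give 2,4,6-tris(allyloxy)benzoic acid F9, and oxalyl chloride with catalytic DMF 2,4,6-tris(allyloxy)benzoyl chloride F10.
- Acylation of 18 with F10 and Et3N, as in step 10, would give (E)-3-(morpholin-4-yl)-2-Q-1-[2,4,6-tris(allyloxy)phenyl]prop-2-en-1-one F11.
- Pd(PPh3)4 and morpholine would free the three phenols to give (E)-3-(morpholin-4-yl)-2-Q-1-(2,4,6-trihydroxyphenyl)prop-2-en-1-one F12, whose ortho hydroxyl adds to the enaminone and expels morpholine on gentle warming to give 26.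

**Step 9.** Elimination from the hydroxy phosphine oxide adduct may be incomplete, or the enamine may hydrolyse during work-up. The fallback is the classical three-stage homologation; it sets out from 12 and returns at 18:
- Wittig reaction with (methoxymethyl)triphenylphosphonium chloride and KN(SiMe3)2 should give (2S)-6-(2-methoxyethenyl)-5-(methoxymethoxy)-2-[(methoxymethoxy)methyl]-2-methyl-2H-chromene F13 as an E/Z mixture.
- Brief treatment with aqueous formic acid in THF at 0 °C should give 2-[(2S)-5-(methoxymethoxy)-2-[(methoxymethoxy)methyl]-2-methyl-2H-chromen-6-yl]acetaldehyde F14.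
- Condensation of F14 with morpholine over MgSO4 gives 18.

## Further compounds

F1 | step 7 | (R)-2-hydroxy-3-(methoxymethoxy)-2-methylpropanal | C[C@@](O)(COCOC)C=O
F2 | step 7 | (S)-1-(methoxymethoxy)-2-methylbut-3-yn-2-ol | C[C@@](O)(COCOC)C#C
F3 | step 7 | 4-fluoro-3-[(3S)-3-hydroxy-4-(methoxymethoxy)-3-methylbut-1-yn-1-yl]-2-(methoxymethoxy)benzaldehyde | C[C@@](O)(COCOC)C#Cc1c(F)ccc(C=O)c1OCOC
F4 | step 7 | 4-fluoro-3-[(1Z,3S)-3-hydroxy-4-(methoxymethoxy)-3-methylbut-1-en-1-yl]-2-(methoxymethoxy)benzaldehyde | C[C@@](O)(COCOC)/C=C\c1c(F)ccc(C=O)c1OCOC
F5 | step 6 | 2-(methoxymethoxy)-4-[2-(methylsulfonyl)ethoxy]-3-vinylbenzaldehyde | COCOc1c(C=O)ccc(OCCS(C)(=O)=O)c1C=C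
F6 | step 6 | 4-hydroxy-2-(methoxymethoxy)-3-vinylbenzaldehyde | COCOc1c(C=O)ccc(O)c1C=C
F7 | step 6 | 4-{[(2S)-1-hydroxy-2-methylbut-3-en-2-yl]oxy}-2-(methoxymethoxy)-3-vinylbenzaldehyde | C[C@@](Oc1ccc(C=O)c(OCOC)c1C=C)(CO)C=C
F8 | step 12 | methyl 2,4,6-tris(allyloxy)benzoate | COC(=O)c1c(OCC=C)cc(OCC=C)cc1OCC=C
F9 | step 12 | 2,4,6-tris(allyloxy)benzoic acid | OC(=O)c1c(OCC=C)cc(OCC=C)cc1OCC=C
F10 | step 12 | 2,4,6-tris(allyloxy)benzoyl chloride | O=C(Cl)c1c(OCC=C)cc(OCC=C)cc1OCC=C
F11 | step 12 | (E)-2-[(2S)-5-(methoxymethoxy)-2-[(methoxymethoxy)methyl]-2-methyl-2H-chromen-6-yl]-3-(morpholin-4-yl)-1-[2,4,6-tris(allyloxy)phenyl]prop-2-en-1-one | C[C@@]1(COCOC)C=Cc2c(ccc(/C(C(=O)c3c(OCC=C)cc(OCC=C)cc3OCC=C)=C\N3CCOCC3)c2OCOC)O1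
F12 | step 12 | (E)-2-[(2S)-5-(methoxymethoxy)-2-[(methoxymethoxy)methyl]-2-methyl-2H-chromen-6-yl]-3-(morpholin-4-yl)-1-(2,4,6-trihydroxyphenyl)prop-2-en-1-one | C[C@@]1(COCOC)C=Cc2c(ccc(/C(C(=O)c3c(O)cc(O)cc3O)=C\N3CCOCC3)c2OCOC)O1
F13 | step 9 | (2S)-6-(2-methoxyethenyl)-5-(methoxymethoxy)-2-[(methoxymethoxy)methyl]-2-methyl-2H-chromene (E/Z mixture) | C[C@@]1(COCOC)C=Cc2c(ccc(C=COC)c2OCOC)O1
F14 | step 9 | 2-[(2S)-5-(methoxymethoxy)-2-[(methoxymethoxy)methyl]-2-methyl-2H-chromen-6-yl]acetaldehyde | C[C@@]1(COCOC)C=Cc2c(ccc(CC=O)c2OCOC)O1
A1 | alternative 1 | 3-{2-hydroxy-3-[(E)-prop-1-enyl]-4-(triisopropylsilyloxy)phenyl}-5,7-bis(methoxymethoxy)-4H-chromen-4-one | C/C=C/c1c(O[Si](C(C)C)(C(C)C)C(C)C)ccc(-c2coc3cc(OCOC)cc(OCOC)c3c2=O)c1O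
A2 | alternative 1 | (E)-3-(4-diazo-3-oxobut-1-en-1-yl)-5,7-bis(methoxymethoxy)-4H-chromen-4-one | [N-]=[N+]=CC(=O)/C=C/c1coc2cc(OCOC)cc(OCOC)c2c1=O
A3 | alternative 1 | (E)-triisopropyl(pent-3-en-1-yn-1-yloxy)silane | C/C=C/C#CO[Si](C(C)C)(C(C)C)C(C)C
A4 | alternative 2 | 2,2-bis[(tert-butyldimethylsilyloxy)methyl]-7,8-dihydro-2H-chromen-5(6H)-one | O=C1CCCC2=C1C=CC(CO[Si](C)(C)C(C)(C)C)(CO[Si](C)(C)C(C)(C)C)O2
A5 | alternative 2 | cyclohexane-1,3-dione | O=C1CCCC(=O)C1
A6 | alternative 2 | 4-(tert-butyldimethylsilyloxy)-3-[(tert-butyldimethylsilyloxy)methyl]but-2-enal | O=CC=C(CO[Si](C)(C)C(C)(C)C)CO[Si](C)(C)C(C)(C)C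
A7 | alternative 3 | 3-{(S)-2-[(tert-butyldimethylsilyloxy)methyl]-5-(methoxymethoxy)-2-methyl-2H-chromen-6-yl}-5,7-bis(methoxymethoxy)-2-(trimethylsilyl)-4H-chromen-4-one | C[C@@]1(CO[Si](C)(C)C(C)(C)C)C=Cc2c(ccc(-c3c([Si](C)(C)C)oc4cc(OCOC)cc(OCOC)c4c3=O)c2OCOC)O1
A8 | alternative 3 | 2-hydroxy-4,6-bis(methoxymethoxy)benzaldehyde | O=Cc1c(O)cc(OCOC)cc1OCOC
A9 | alternative 3 | (S)-tert-butyl{[5-(methoxymethoxy)-2-methyl-6-[(trimethylsilyl)ethynyl]-2H-chromen-2-yl]methoxy}dimethylsilane | C[C@@]1(CO[Si](C)(C)C(C)(C)C)C=Cc2c(ccc(C#C[Si](C)(C)C)c2OCOC)O1
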